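**Strategy.** The carbocycle is assembled by an anionic [4+2] ring transformation (chromene numbering). It exploits C-4a being both the α-carbon of the C-5 ketone and the attachment point of the vinylogous-ester carbon C-8a of the pyran ring. The enolate of a 5-selanyl δ-lactone adds to C-2 of a 2-methoxy-4-pyranone (C4a–C8a). The pyranone opens to a diketonate that acylates itself on the lactone carbonyl (C5–C6), and the released lactone oxygen becomes O-1 on C-8a. The precursors are a γ-pyrone that hides the acyl triketone and a seleno-lactone whose C–Se centre, from an asymmetric selenolactonisation, steers C-4a and is later eliminated to the C3=C4 alkene.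

Key step: step 8

Assumption: the enol tautomer drawn for the target is taken as representative of the equilibrating β-triketone forms; the stereocentre C-4a is (R).

**Step 1**
Reactants: 1 ethyl acetoacetate; 2 1-bromo-3-methylbut-2-ene (prenyl bromide)
Product: 3 ethyl 2-acetyl-5-methylhex-4-enoate
Conditions: K2CO3, acetone, reflux
Reagents that add atoms: none
Why: Acetoacetic ester C-alkylation with an allylic bromide; one equivalent of bromide with a carbonate base should keep dialkylation low.

**Step 2**
Reactants: 3 ethyl 2-acetyl-5-methylhex-4-enoate; 4 N-methoxy-N-methyl-2-methylpropanamide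
Product: 5 ethyl 6-methyl-2-(3-methylbut-2-en-1-yl)-3,5-dioxoheptanoate
Conditions: NaH, THF, 0 °C; n-BuLi, 0 °C; then 4, −78 → 0 °C; aq. HCl
Reagents that add atoms: none
Why: γ-Acylation of the 1,3-dicarbonyl dianion at its terminal carbon; the Weinreb amide stops at the chelated tetrahedral adduct, so the diketo ester is released only on work-up.

**Step 3**
Reactants: 5 ethyl 6-methyl-2-(3-methylbut-2-en-1-yl)-3,5-dioxoheptanoate
Product: 6 4-hydroxy-3-(3-methylbut-2-en-1-yl)-6-(propan-2-yl)-2H-pyran-2-one
Conditions: DBU, PhMe, reflux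
Reagents that add atoms: none
Why: Base-mediated enol lactonisation of a 3,5-dioxo ester to the 4-hydroxy-2-pyranone with loss of ethanol.

**Step 4**
Reactants: 6 4-hydroxy-3-(3-methylbut-2-en-1-yl)-6-(propan-2-yl)-2H-pyran-2-one
Product: 7 2-methoxy-3-(3-methylbut-2-en-1-yl)-6-(propan-2-yl)-4H-pyran-4-one
Conditions: MeOTf (1.1 equiv), CH2Cl2, 0 → 23 °C; aq. NaHCO3
Reagents that add atoms: methyl trifluoromethanesulfonate, COS(=O)(=O)C(F)(F)F
Why: Kinetic O-methylation of the neutral hydroxypyranone by a hard methylating agent should occur on the lactone carbonyl oxygen (the nucleophilic end of the vinylogous acid), and the 4-hydroxy-2-methoxypyrylium ion then loses a proton to give the 2-methoxy-4-pyranone.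

**Step 5**
Reactants: 8 dimethyl malonate; 2 1-bromo-3-methylbut-2-ene
Product: 9 dimethyl 2,2-bis(3-methylbut-2-en-1-yl)propanedioate
Conditions: NaH (2.2 equiv), THF/DMF, 0 → 23 °C; 2 (2.2 equiv)
Reagents that add atoms: none
Why: Double malonic ester alkylation with an allylic bromide.

**Step 6**
Reactants: 9 dimethyl 2,2-bis(3-methylbut-2-en-1-yl)propanedioate
Product: 11 5-methyl-2-(3-methylbut-2-en-1-yl)hex-4-enoic acid, via diprenylmalonic acid 10 (not isolated)
Conditions: KOH, MeOH/H2O, reflux; HCl, 0 °C; then pyridine, 110 °C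
Reagents that add atoms: potassium hydroxide, [K+].[OH-]
Why: Saponification followed by thermal decarboxylation of the malonic acid in pyridine, which avoids acid-catalysed lactonisation onto the prenyl groups.

**Step 7**
Reactants: 11 5-methyl-2-(3-methylbut-2-en-1-yl)hex-4-enoic acid
Product: 12 (5S)-6,6-dimethyl-3-(3-methylbut-2-en-1-yl)-5-(phenylselanyl)oxan-2-one (both C-3 epimers)
Conditions: N-(phenylselanyl)phthalimide (1.0 equiv), hydroquinidine or hydroquinine 1,4-phthalazinediyl diether [(DHQD)2PHAL or (DHQ)2PHAL, 10 mol %; pseudo-enantiomer chosen for the (5S) product], CH2Cl2–PhMe, −78 °C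
Reagents that add atoms: N-(phenylselanyl)phthalimide, O=C1N([Se]c2ccccc2)C(=O)c2ccccc12
Why: Catalytic asymmetric selenolactonisation with anti addition and Markovnikov (6-endo) opening of the seleniranium ion at the tertiary carbon; the cinchona catalyst should make cyclisation of the rapidly equilibrating seleniranium ions enantioselective and so set C-5, both C-3 epimers are carried on because C-3 is enolised in step 8, and the catalyst that leads to the drawn configuration would be found by a test reaction.

**Step 8**
Reactants: 12 (5S)-6,6-dimethyl-3-(3-methylbut-2-en-1-yl)-5-(phenylselanyl)oxan-2-one; 7 2-methoxy-3-(3-methylbut-2-en-1-yl)-6-(propan-2-yl)-4H-pyran-4-one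
Product: 15 (3S,4aR)-7-hydroxy-2,2-dimethyl-4a,8-bis(3-methylbut-2-en-1-yl)-6-(2-methylpropanoyl)-3-(phenylselanyl)-3,4-dihydro-2H-chromen-5(4aH)-one, via ring-opened Michael adduct 13 (not isolated), via hydroxy methoxy dienone 14 (not isolated)
Conditions: LiN(SiMe3)2 (1.1 equiv), THF, −78 °C; then 7, −78 → 40 °C; AcOH; then PPTS (5 mol %), 4 Å MS, PhMe, 50 °C
Reagents that add atoms: none
Why: The lithium enolate of 12 (C-3 epimers converge) should add through carbon to C-2 of γ-pyrone 7, the only site from which β-elimination of the ring oxygen gives the stabilised diketonate 13; its central carbon then attacks the lactone carbonyl in a Claisen (Dieckmann-type) closure, the tetrahedral intermediate ejects the tertiary alkoxide, and this oxygen ends on the methoxy-bearing vinylogous-ester carbon with loss of methanol, directly or from 14 on the mild acid finish. The closest known reactions are Michael–Claisen annulations of ester-stabilised carbanions with pyranones and enones (Staunton–Weinreb and Hauser–Kraus type) and carbanion-induced ring transformations of pyranones. The carbocycle closes 6-exo-trig at the lactone C=O and the pyran closes 6-exo-trig by oxygen addition–elimination at C-8a. C-4a is controlled by the C–Se centre: the half-chair enolate should be attacked axially anti to the C-5 selanyl group, because the syn approach is either 1,3-diaxial to SePh or an equatorial approach past the axial C-6 methyl, so (5S) should give (4aR). The step needs C- over O-attack of the enolate, C-2 over C-4 or C-6 attack on 7, and oxygen delivery to C-8a rather than C-5; these should be secured by reversible carbonyl addition against irreversible ring opening and by the single OMe-marked vinylogous ester, while the E/Z isomers of push–pull alkene 13 equilibrate.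

**Step 9**
Reactants: 15 (3S,4aR)-7-hydroxy-2,2-dimethyl-4a,8-bis(3-methylbut-2-en-1-yl)-6-(2-methylpropanoyl)-3-(phenylselanyl)-3,4-dihydro-2H-chromen-5(4aH)-one
Product: 17 (4aR)-7-hydroxy-2,2-dimethyl-4a,8-bis(3-methylbut-2-en-1-yl)-6-(2-methylpropanoyl)-2H-chromen-5(4aH)-one (CNP0119032.1), via selenoxide 16 (not isolated)
Conditions: mCPBA (1.0 equiv), CH2Cl2, −78 °C; then Et3N, −78 → 23 °C
Reagents that add atoms: none
Why: Selenide oxidation at −78 °C is much faster than epoxidation of the trisubstituted alkenes, and the selenoxide syn-elimination can only take a C-4 hydrogen because C-2 is quaternary, so the cis C3=C4 alkene should form and the temporary C-3 stereocentre is erased without touching C-4a.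

**Compound list**
1 | ethyl acetoacetate | CCOC(=O)CC(C)=O | starting material
2 | 1-bromo-3-methylbut-2-ene | CC(C)=CCBr | starting material
3 | ethyl 2-acetyl-5-methylhex-4-enoate | CCOC(=O)C(CC=C(C)C)C(C)=O | intermediate
4 | N-methoxy-N-methyl-2-methylpropanamide | CC(C)C(=O)N(C)OC | starting material
5 | ethyl 6-methyl-2-(3-methylbut-2-en-1-yl)-3,5-dioxoheptanoate | CCOC(=O)C(CC=C(C)C)C(=O)CC(=O)C(C)C | intermediate
6 | 4-hydroxy-3-(3-methylbut-2-en-1-yl)-6-(propan-2-yl)-2H-pyran-2-one | CC(C)C1=CC(O)=C(CC=C(C)C)C(=O)O1 | intermediate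
7 | 2-methoxy-3-(3-methylbut-2-en-1-yl)-6-(propan-2-yl)-4H-pyran-4-one | COC1=C(CC=C(C)C)C(=O)C=C(C(C)C)O1 | intermediate
8 | dimethyl malonate | COC(=O)CC(=O)OC | starting material
9 | dimethyl 2,2-bis(3-methylbut-2-en-1-yl)propanedioate | COC(=O)C(CC=C(C)C)(CC=C(C)C)C(=O)OC | intermediate
10 | 2,2-bis(3-methylbut-2-en-1-yl)propanedioic acid | OC(=O)C(CC=C(C)C)(CC=C(C)C)C(O)=O | intermediate
11 | 5-methyl-2-(3-methylbut-2-en-1-yl)hex-4-enoic acid | CC(C)=CCC(CC=C(C)C)C(O)=O | intermediate
12 | (5S)-6,6-dimethyl-3-(3-methylbut-2-en-1-yl)-5-(phenylselanyl)oxan-2-one, both C-3 epimers | CC(C)=CCC1C[C@H]([Se]c2ccccc2)C(C)(C)OC1=O | intermediate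
13 | (3R,5S)-3-[(1E)-1-methoxy-6-methyl-2-(3-methylbut-2-en-1-yl)-3,5-dioxohept-1-en-1-yl]-6,6-dimethyl-3-(3-methylbut-2-en-1-yl)-5-(phenylselanyl)oxan-2-one (formed as its lithium diketonate) | CC(C)C(=O)CC(=O)/C(CC=C(C)C)=C(/OC)[C@@]1(CC=C(C)C)C[C@H]([Se]c2ccccc2)C(C)(C)OC1=O | intermediate
14 | (6R)-3-hydroxy-6-[(2S)-3-hydroxy-3-methyl-2-(phenylselanyl)butyl]-5-methoxy-4,6-bis(3-methylbut-2-en-1-yl)-2-(2-methylpropanoyl)cyclohexa-2,4-dien-1-one | COC1=C(CC=C(C)C)C(O)=C(C(=O)C(C)C)C(=O)[C@]1(CC=C(C)C)C[C@H]([Se]c2ccccc2)C(C)(C)O | intermediate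
15 | (3S,4aR)-7-hydroxy-2,2-dimethyl-4a,8-bis(3-methylbut-2-en-1-yl)-6-(2-methylpropanoyl)-3-(phenylselanyl)-3,4-dihydro-2H-chromen-5(4aH)-one | CC(C)=CCC1=C2OC(C)(C)[C@@H]([Se]c3ccccc3)C[C@@]2(CC=C(C)C)C(=O)C(C(=O)C(C)C)=C1O | intermediate
16 | Se-oxide of 15 (either configuration at selenium) | CC(C)=CCC1=C2OC(C)(C)[C@@H]([Se](=O)c3ccccc3)C[C@@]2(CC=C(C)C)C(=O)C(C(=O)C(C)C)=C1O | intermediate
17 | (4aR)-7-hydroxy-2,2-dimethyl-4a,8-bis(3-methylbut-2-en-1-yl)-6-(2-methylpropanoyl)-2H-chromen-5(4aH)-one | CC(C)=CCC1=C2OC(C)(C)C=C[C@@]2(CC=C(C)C)C(=O)C(C(=O)C(C)C)=C1O | target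

**Totals.** Total step count: 9. Longest linear sequence: 6 steps (steps 1, 2, 3, 4, 8, 9).

**Steps most likely to fail**

1. Step 8. The hindered tertiary enolate may fail to add at C-2 of the weakly electrophilic pyranone (proton transfer from the isopropyl group or reversible carbonyl addition may win), the Claisen closure may stall, or the facial selectivity may be poor. Fallback: the two bonds would be made in separate operations, setting out from 12. Silylation of its lithium enolate (LiN(SiMe3)2, TBSCl, THF, −78 °C) should give the silyl ketene acetal F1. Mukaiyama–Michael addition of F1 to 7, activated as its 4-silyloxypyrylium ion by TBSOTf in CH2Cl2 at −78 °C and followed by loss of the silyl methyl ether, should give the 2-lactonyl-4-pyranone F2 under the same 1,3-trans control. NaOMe in MeOH should then open the lactone; the freed tertiary alkoxide adds to C-2 of the pyranone, the ring opens and the diketonate closes on the methyl ester, which comes back to the route at 15.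

2. Step 7. Cyclisation may take the 5-exo course to the γ-lactone, or the enantioselectivity may be low through seleniranium transfer between alkenes. Fallback: the C–Se centre would be set by epoxide opening, setting out from 11. Esterification (MeI, K2CO3, DMF) gives the methyl ester F3. Shi epoxidation (fructose-derived ketone, KHSO5 as Oxone, K2CO3, MeCN–dimethoxymethane–buffer, 0 °C, oxidant limiting so that one prenyl group reacts) should give the (R)-mono-epoxide F4; the enantiomeric ketone would be used if the sense is opposite. Sodium phenylselenide (PhSeSePh, NaBH4, EtOH) opens the epoxide at the secondary carbon with inversion, and the tertiary alkoxide lactonises on the ester, which comes back at 12.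

3. Step 4. Methylation may go to O-4 and give the 4-methoxy-2-pyranone, or the prenyl alkene may be alkylated. Fallback: the 4-oxygen would be blocked first, setting out from 6. Silylation (TBSCl, imidazole, DMF) gives the 4-silyloxy-2-pyranone F5. MeOTf can then only alkylate the lactone carbonyl oxygen, giving the pyrylium triflate F6. Fluoride (KF, MeOH) removes the silyl group and returns the route at 7.

**Further compounds**
F1 | step 8 | tert-butyl{[(3S)-2,2-dimethyl-5-(3-methylbut-2-en-1-yl)-3-(phenylselanyl)-3,4-dihydro-2H-pyran-6-yl]oxy}dimethylsilane | CC(C)=CCC1=C(O[Si](C)(C)C(C)(C)C)OC(C)(C)[C@@H]([Se]c2ccccc2)C1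
F2 | step 8 | (3R,5S)-6,6-dimethyl-3-(3-methylbut-2-en-1-yl)-3-[3-(3-methylbut-2-en-1-yl)-4-oxo-6-(propan-2-yl)-4H-pyran-2-yl]-5-(phenylselanyl)oxan-2-one | CC(C)C1=CC(=O)C(CC=C(C)C)=C(O1)[C@@]2(CC=C(C)C)C[C@H]([Se]c3ccccc3)C(C)(C)OC2=O
F3 | step 7 | methyl 5-methyl-2-(3-methylbut-2-en-1-yl)hex-4-enoate | COC(=O)C(CC=C(C)C)CC=C(C)C
F4 | step 7 | methyl 2-{[(2R)-3,3-dimethyloxiran-2-yl]methyl}-5-methylhex-4-enoate (both C-2 epimers) | COC(=O)C(CC=C(C)C)C[C@H]1OC1(C)C
F5 | step 4 | 4-[(tert-butyldimethylsilyl)oxy]-3-(3-methylbut-2-en-1-yl)-6-(propan-2-yl)-2H-pyran-2-one | CC(C)C1=CC(O[Si](C)(C)C(C)(C)C)=C(CC=C(C)C)C(=O)O1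
F6 | step 4 | 4-[(tert-butyldimethylsilyl)oxy]-2-methoxy-3-(3-methylbut-2-en-1-yl)-6-(propan-2-yl)pyrylium trifluoromethanesulfonate | COc1[o+]c(C(C)C)cc(O[Si](C)(C)C(C)(C)C)c1CC=C(C)C.[O-]S(=O)(=O)C(F)(F)F
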